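Everything rests on hiding the Z-configured, ethyl-bearing C8=C9 double bond inside a temporary six-membered unsaturated lactone made of O, C7, C8, C9, C10 and C11: C7 and C10 must sit cis in such a ring, so ring size alone fixes the geometry. Ring-closing metathesis of the 2-ethylacrylate ester of (S)-2-methylbut-3-en-1-ol forms the C8=C9 bond and closes this lactone in one operation. Opening the ring afterwards gives a C7 aldehyde for Wittig union with the C1–C6 dihydropyran (ring A, carried as a lactol acetal) and a C11 iodide for B-alkyl Suzuki coupling with the C12–C24 dienyl iodide, itself built by two Evans aldol reactions.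

Key step: step 7

Remark: atoms are numbered from the lactone carbonyl (C1) along the chain to the carboxylic acid (C24); the acetal centre C1 is drawn as the anomer trans to the C5 substituent (expected from the anomeric effect), which is of no consequence because C1 ends as the lactone carbonyl.

**Part 1. C7–C11 unit through the lactone template**

Step 1
Reactants: 1 methyl (R)-3-hydroxy-2-methylpropanoate
Product: 2 methyl (R)-3-[(tert-butyldimethylsilyl)oxy]-2-methylpropanoate
Conditions: TBSCl, imidazole, CH2Cl2, 0 °C → rt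
Reagents that add atoms: tert-butyldimethylsilyl chloride, CC(C)(C)[Si](C)(C)Cl
Why: Silylation of an unhindered primary alcohol with a silyl chloride and imidazole is routine and does not touch the α-stereocentre of the ester.

Step 2
Reactants: 2 methyl (R)-3-[(tert-butyldimethylsilyl)oxy]-2-methylpropanoate
Product: 3 (S)-3-[(tert-butyldimethylsilyl)oxy]-2-methylpropan-1-ol
Conditions: i-Bu2AlH (2.2 equiv), CH2Cl2, −78 → 0 °C
Reagents that add atoms: none
Why: Aluminium hydride reduction of the methyl ester to the primary alcohol is non-basic, so the methyl-bearing stereocentre should be preserved.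

Step 3
Reactants: 3 (S)-3-[(tert-butyldimethylsilyl)oxy]-2-methylpropan-1-ol
Product: 4 (R)-3-[(tert-butyldimethylsilyl)oxy]-2-methylpropanal
Conditions: Dess–Martin periodinane, NaHCO3, CH2Cl2, 0 °C → rt
Reagents that add atoms: none
Why: Buffered Dess–Martin oxidation should give the α-branched aldehyde without epimerisation, provided it is used at once.

Step 4
Reactants: 4 (R)-3-[(tert-butyldimethylsilyl)oxy]-2-methylpropanal
Product: 5 (S)-tert-butyldimethyl[(2-methylbut-3-en-1-yl)oxy]silane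
Conditions: Ph3PCH3Br, n-BuLi, THF, 0 °C; then 4, −78 °C → rt
Reagents that add atoms: methyltriphenylphosphonium bromide, C[P+](c1ccccc1)(c1ccccc1)c1ccccc1.[Br-]
Why: Wittig methylenation with the non-stabilised ylide is fast at low temperature, so olefination should outrun enolisation of the α-chiral aldehyde.

Step 5
Reactants: 5 (S)-tert-butyldimethyl[(2-methylbut-3-en-1-yl)oxy]silane
Product: 6 (S)-2-methylbut-3-en-1-ol
Conditions: Bu4NF, THF, 0 °C → rt
Reagents that add atoms: none
Why: Fluoride cleaves the silyl ether through Si–F bond formation; the volatile alcohol is distilled carefully or carried on as a dried solution.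

Step 6
Reactants: 6 (S)-2-methylbut-3-en-1-ol; 7 2-ethylacrylic acid
Product: 8 (S)-2-methylbut-3-en-1-yl 2-ethylacrylate
Conditions: DCC, DMAP (cat.), CH2Cl2, 0 °C → rt
Reagents that add atoms: none
Why: Steglich esterification (carbodiimide activation, DMAP acyl transfer) joins the primary alcohol to the α-substituted acrylic acid under neutral conditions.

Step 7
Reactants: 8 (S)-2-methylbut-3-en-1-yl 2-ethylacrylate
Product: 9 (S)-3-ethyl-5-methyl-5,6-dihydro-2H-pyran-2-one
Conditions: second-generation Grubbs catalyst (H2IMes)(PCy3)Cl2Ru=CHPh (5 mol%), 1,4-benzoquinone (10 mol%), toluene (0.01 M), 80 °C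
Reagents that add atoms: none
Why: The ruthenium benzylidene first exchanges onto the unhindered monosubstituted vinyl group at C9, and the new alkylidene adds intramolecularly across the 1,1-disubstituted, electron-poor acrylate alkene to give a ruthenacyclobutane that collapses to the C8=C9 bond, loss of ethylene driving the reaction forward. The closest known reaction type is ring-closing metathesis of α-substituted acrylates of homoallylic alcohols to α-substituted α,β-unsaturated δ-lactones. The single ring, the six-membered lactone O–C7–C8–C9–C10–C11, is closed by this intramolecular olefin metathesis between the two terminal alkenes of the ester. No stereocentre is created, and C10 comes unchanged from the hydroxy ester 1. The only selectivity needed is the geometry of the trisubstituted alkene, and the ring secures it because a six-membered ring can hold only the cis alkene, which places C7 and C10 on the same side (Z); high dilution suppresses intermolecular metathesis and benzoquinone suppresses ruthenium hydride isomerisation at allylic C10.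

Step 8
Reactants: 9 (S)-3-ethyl-5-methyl-5,6-dihydro-2H-pyran-2-one
Product: 10 (S,Z)-2-ethyl-5-hydroxy-N-methoxy-N,4-dimethylpent-2-enamide
Conditions: MeNH(OMe)·HCl, AlMe3, CH2Cl2, 0 °C → rt
Reagents that add atoms: N,O-dimethylhydroxylamine hydrochloride, CNOC.Cl
Why: Weinreb aminolysis of the lactone by the aluminium amide is an acyl substitution that cannot alter the C8=C9 geometry and releases the C11 hydroxyl, so the two ends of the ring emerge differentiated.

Step 9
Reactants: 10 (S,Z)-2-ethyl-5-hydroxy-N-methoxy-N,4-dimethylpent-2-enamide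
Product: 11 (S,Z)-5-[(tert-butyldimethylsilyl)oxy]-2-ethyl-N-methoxy-N,4-dimethylpent-2-enamide
Conditions: TBSCl, imidazole, DMF, rt
Reagents that add atoms: tert-butyldimethylsilyl chloride, CC(C)(C)[Si](C)(C)Cl
Why: Immediate silylation of the primary alcohol prevents re-closure to the lactone and masks the C11 oxygen for the olefination.

Step 10
Reactants: 11 (S,Z)-5-[(tert-butyldimethylsilyl)oxy]-2-ethyl-N-methoxy-N,4-dimethylpent-2-enamide
Product: 12 (S,Z)-5-[(tert-butyldimethylsilyl)oxy]-2-ethyl-4-methylpent-2-enal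
Conditions: i-Bu2AlH, THF, −78 °C
Reagents that add atoms: none
Why: Hydride reduction of a Weinreb amide stops at the aldehyde through the stable chelated tetrahedral intermediate, so the Z-enal should form without over-reduction or isomerisation.

**Part 2. C1–C6 dihydropyran (ring A)**

Step 11
Reactants: 13 (tert-butyldimethylsilyloxy)acetaldehyde
Product: 14 (2R,3S)-1-[(tert-butyldimethylsilyl)oxy]-3-methylpent-4-en-2-ol
Conditions: cis-2-butene, KOt-Bu, n-BuLi, THF, −78 → −45 °C; (+)-Ipc2BOMe, −78 °C; BF3·OEt2; then 13, −78 °C; NaOH, H2O2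
Reagents that add atoms: cis-but-2-ene, C/C=C\C
Why: Brown asymmetric crotylboration: the (Z)-crotylborane adds through a closed chair transition state to give the syn homoallylic alcohol (C4 methyl and C5 oxygen), and the isopinocampheyl groups from (+)-Ipc2BOMe select the aldehyde face that gives the (2R,3S) isomer.

Step 12
Reactants: 14 (2R,3S)-1-[(tert-butyldimethylsilyl)oxy]-3-methylpent-4-en-2-ol
Product: 15 (2R,3S)-1-[(tert-butyldimethylsilyl)oxy]-3-methylpent-4-en-2-yl acrylate
Conditions: acryloyl chloride, i-Pr2NEt, CH2Cl2, −78 → 0 °C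
Reagents that add atoms: acryloyl chloride, C=CC(=O)Cl
Why: Acylation of the secondary alcohol with an acid chloride and a hindered amine base is routine and brings in C1–C3.

Step 13
Reactants: 15 (2R,3S)-1-[(tert-butyldimethylsilyl)oxy]-3-methylpent-4-en-2-yl acrylate
Product: 16 (5S,6R)-6-{[(tert-butyldimethylsilyl)oxy]methyl}-5-methyl-5,6-dihydro-2H-pyran-2-one
Conditions: second-generation Grubbs catalyst (H2IMes)(PCy3)Cl2Ru=CHPh (3 mol%), CH2Cl2 (0.01 M), 40 °C
Reagents that add atoms: none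
Why: Ring-closing metathesis of the acrylate of a homoallylic alcohol is an established route to 5,6-dihydro-2H-pyran-2-ones, and the ring makes the C2=C3 alkene cis.

Step 14
Reactants: 16 (5S,6R)-6-{[(tert-butyldimethylsilyl)oxy]methyl}-5-methyl-5,6-dihydro-2H-pyran-2-one
Product: 17 (5S,6R)-6-{[(tert-butyldimethylsilyl)oxy]methyl}-5-methyl-5,6-dihydro-2H-pyran-2-ol (anomer mixture)
Conditions: i-Bu2AlH (1.1 equiv), CH2Cl2, −78 °C
Reagents that add atoms: none
Why: One equivalent of hydride at −78 °C adds 1,2 to the lactone carbonyl and stops at the lactol because the aluminium hemiacetal survives until work-up.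

Step 15
Reactants: 17 (5S,6R)-6-{[(tert-butyldimethylsilyl)oxy]methyl}-5-methyl-5,6-dihydro-2H-pyran-2-ol
Product: 18 tert-butyl{[(2R,3S,6R)-6-isopropoxy-3-methyl-3,6-dihydro-2H-pyran-2-yl]methoxy}dimethylsilane
Conditions: i-PrOH, PPTS (cat.), rt
Reagents that add atoms: propan-2-ol, CC(C)O
Why: Acid-catalysed acetalisation through the allylic oxocarbenium ion converts the lactol into a base-stable isopropyl acetal, the anomeric effect favouring the axial alkoxy group.

Step 16
Reactants: 18 tert-butyl{[(2R,3S,6R)-6-isopropoxy-3-methyl-3,6-dihydro-2H-pyran-2-yl]methoxy}dimethylsilane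
Product: 19 [(2R,3S,6R)-6-isopropoxy-3-methyl-3,6-dihydro-2H-pyran-2-yl]methanol
Conditions: Bu4NF, THF, 0 °C → rt
Reagents that add atoms: none
Why: Fluoride removes the primary silyl ether, and the acetal is inert to these basic conditions.

Step 17
Reactants: 19 [(2R,3S,6R)-6-isopropoxy-3-methyl-3,6-dihydro-2H-pyran-2-yl]methanol
Product: 20 (2R,3S,6R)-2-(iodomethyl)-6-isopropoxy-3-methyl-3,6-dihydro-2H-pyran
Conditions: I2, PPh3, imidazole, CH2Cl2, 0 °C → rt
Reagents that add atoms: iodine, II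
Why: Appel-type iodination converts the primary alcohol into the iodide, with imidazole keeping the medium non-acidic for the acetal.

Step 18
Reactants: 20 (2R,3S,6R)-2-(iodomethyl)-6-isopropoxy-3-methyl-3,6-dihydro-2H-pyran
Product: 21 tributyl{[(2R,3S,6R)-6-isopropoxy-3-methyl-3,6-dihydro-2H-pyran-2-yl]methyl}phosphonium iodide
Conditions: PBu3, MeCN, 80 °C
Reagents that add atoms: tributylphosphine, CCCCP(CCCC)CCCC
Why: SN2 quaternisation of the strongly nucleophilic trialkylphosphine by the primary iodide should give the phosphonium salt.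

**Part 3. C1–C11 iodide**

Step 19
Reactants: 21 tributyl{[(2R,3S,6R)-6-isopropoxy-3-methyl-3,6-dihydro-2H-pyran-2-yl]methyl}phosphonium iodide; 12 (S,Z)-5-[(tert-butyldimethylsilyl)oxy]-2-ethyl-4-methylpent-2-enal
Product: 23 tert-butyl({(2S,3Z,5E)-4-ethyl-6-[(2S,3S,6R)-6-isopropoxy-3-methyl-3,6-dihydro-2H-pyran-2-yl]-2-methylhexa-3,5-dien-1-yl}oxy)dimethylsilane, via phosphonium ylide 22 (not isolated)
Conditions: LiCH2S(O)CH3, toluene, −78 °C; then 12, −78 °C → rt
Reagents that add atoms: none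
Why: Wittig olefination: the ylide adds to the Z-enal at −78 °C faster than it can enolise it, and tributylphosphonium ylides generated with a lithium base in toluene are known to favour the E-alkene, so the (6E,8Z)-diene should result.

Step 20
Reactants: 23 tert-butyl({(2S,3Z,5E)-4-ethyl-6-[(2S,3S,6R)-6-isopropoxy-3-methyl-3,6-dihydro-2H-pyran-2-yl]-2-methylhexa-3,5-dien-1-yl}oxy)dimethylsilane
Product: 24 (2S,3Z,5E)-4-ethyl-6-[(2S,3S,6R)-6-isopropoxy-3-methyl-3,6-dihydro-2H-pyran-2-yl]-2-methylhexa-3,5-dien-1-ol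
Conditions: Bu4NF, THF, 0 °C
Reagents that add atoms: none
Why: Fluoride removes the primary silyl ether while the acetal and the diene are stable to it.

Step 21
Reactants: 24 (2S,3Z,5E)-4-ethyl-6-[(2S,3S,6R)-6-isopropoxy-3-methyl-3,6-dihydro-2H-pyran-2-yl]-2-methylhexa-3,5-dien-1-ol
Product: 25 (2S,3S,6R)-2-[(1E,3Z,5S)-3-ethyl-6-iodo-5-methylhexa-1,3-dien-1-yl]-6-isopropoxy-3-methyl-3,6-dihydro-2H-pyran
Conditions: I2, PPh3, imidazole, CH2Cl2, 0 °C
Reagents that add atoms: iodine, II
Why: Appel-type iodination under imidazole buffering tolerates the acetal and the diene and provides the C11 iodide.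

**Part 4. C12–C24 dienyl iodide**

Step 22
Reactants: 3 (S)-3-[(tert-butyldimethylsilyl)oxy]-2-methylpropan-1-ol
Product: 26 (R)-tert-butyl(3-iodo-2-methylpropoxy)dimethylsilane
Conditions: I2, PPh3, imidazole, CH2Cl2, 0 °C → rt
Reagents that add atoms: iodine, II
Why: Appel-type iodination of the primary alcohol leaves the adjacent stereocentre (future C20) untouched.

Step 23
Reactants: 26 (R)-tert-butyl(3-iodo-2-methylpropoxy)dimethylsilane
Product: 29 ethyl (S,E)-6-[(tert-butyldimethylsilyl)oxy]-3,5-dimethylhex-2-enoate, via alkyllithium 27 (not isolated), via lithium dialkylcuprate 28 (not isolated)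
Conditions: t-BuLi (2 equiv per iodide), Et2O, −78 °C; CuBr·SMe2 (0.5 equiv), −40 °C; ethyl but-2-ynoate (0.45 equiv), THF, −78 °C; MeOH, −78 °C
Reagents that add atoms: ethyl but-2-ynoate, CC#CC(=O)OCC
Why: Lithium–iodine exchange and transmetalation give a Gilman cuprate that adds syn across the ynoate (carbocupration), and protonation of the vinylcopper at −78 °C keeps that geometry, so C21 and the ester should end up trans (E).

Step 24
Reactants: 29 ethyl (S,E)-6-[(tert-butyldimethylsilyl)oxy]-3,5-dimethylhex-2-enoate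
Product: 30 ethyl (S,E)-6-hydroxy-3,5-dimethylhex-2-enoate
Conditions: HF·pyridine, THF, 0 °C → rt
Reagents that add atoms: none
Why: Acidic fluoride cleaves the primary silyl ether without base, so the enoate is left alone.

Step 25
Reactants: 30 ethyl (S,E)-6-hydroxy-3,5-dimethylhex-2-enoate
Product: 31 ethyl (S,E)-3,5-dimethyl-6-oxohex-2-enoate
Conditions: Dess–Martin periodinane, NaHCO3, CH2Cl2, 0 °C → rt
Reagents that add atoms: none
Why: Buffered Dess–Martin oxidation should give the α-methyl aldehyde without epimerisation at C20.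

Step 26
Reactants: 31 ethyl (S,E)-3,5-dimethyl-6-oxohex-2-enoate; 32 (S)-4-benzyl-3-propionyloxazolidin-2-one
Product: 34 ethyl (2E,5S,6R,7S)-8-[(S)-4-benzyl-2-oxooxazolidin-3-yl]-6-hydroxy-3,5,7-trimethyl-8-oxooct-2-enoate, via Z-boron enolate 33 (not isolated)
Conditions: Bu2BOTf, Et3N, CH2Cl2, −78 → 0 °C; then 31, −78 → 0 °C; pH 7 buffer, MeOH, H2O2
Reagents that add atoms: none
Why: Evans syn aldol: the Z-boron enolate reacts through a Zimmerman–Traxler chair on the face dictated by the (S)-benzyl oxazolidinone, which sets C18 (S) and C19 (R) and should override the weaker facial bias of the α-methyl aldehyde.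

Step 27
Reactants: 34 ethyl (2E,5S,6R,7S)-8-[(S)-4-benzyl-2-oxooxazolidin-3-yl]-6-hydroxy-3,5,7-trimethyl-8-oxooct-2-enoate
Product: 35 ethyl (2E,5S,6R,7S)-8-[(S)-4-benzyl-2-oxooxazolidin-3-yl]-6-[(tert-butyldimethylsilyl)oxy]-3,5,7-trimethyl-8-oxooct-2-enoate
Conditions: TBSOTf, 2,6-lutidine, CH2Cl2, 0 °C
Reagents that add atoms: tert-butyldimethylsilyl trifluoromethanesulfonate, CC(C)(C)[Si](C)(C)OS(=O)(=O)C(F)(F)F
Why: A silyl triflate with 2,6-lutidine silylates the hindered secondary aldol hydroxyl without retro-aldol cleavage.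

Step 28
Reactants: 35 ethyl (2E,5S,6R,7S)-8-[(S)-4-benzyl-2-oxooxazolidin-3-yl]-6-[(tert-butyldimethylsilyl)oxy]-3,5,7-trimethyl-8-oxooct-2-enoate
Product: 36 ethyl (2E,5S,6R,7R)-6-[(tert-butyldimethylsilyl)oxy]-8-hydroxy-3,5,7-trimethyloct-2-enoate
Conditions: LiBH4, MeOH (1 equiv), THF, 0 °C
Reagents that add atoms: none
Why: LiBH4 cleaves the activated N-acyl oxazolidinone reductively to the primary alcohol far faster than it attacks the β,β-disubstituted conjugated ethyl ester at 0 °C.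

Step 29
Reactants: 36 ethyl (2E,5S,6R,7R)-6-[(tert-butyldimethylsilyl)oxy]-8-hydroxy-3,5,7-trimethyloct-2-enoate
Product: 37 ethyl (2E,5S,6R,7S)-6-[(tert-butyldimethylsilyl)oxy]-3,5,7-trimethyl-8-oxooct-2-enoate
Conditions: Dess–Martin periodinane, NaHCO3, CH2Cl2, 0 °C → rt
Reagents that add atoms: none
Why: Buffered Dess–Martin oxidation gives the C17 aldehyde without epimerisation at C18 or β-elimination of the silyloxy group.

Step 30
Reactants: 38 (R)-4-benzyloxazolidin-2-one
Product: 39 (R)-4-benzyl-3-[(E)-but-2-enoyl]oxazolidin-2-one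
Conditions: n-BuLi, THF, −78 °C; then (E)-crotonyl chloride, −78 → 0 °C
Reagents that add atoms: (E)-but-2-enoyl chloride, C/C=C/C(=O)Cl
Why: N-Acylation of the lithiated oxazolidinone with an acid chloride is the standard preparation of N-enoyl imides.

Step 31
Reactants: 37 ethyl (2E,5S,6R,7S)-6-[(tert-butyldimethylsilyl)oxy]-3,5,7-trimethyl-8-oxooct-2-enoate; 39 (R)-4-benzyl-3-[(E)-but-2-enoyl]oxazolidin-2-one
Product: 41 ethyl (2E,5S,6R,7R,8S,9R)-9-[(R)-4-benzyl-2-oxooxazolidine-3-carbonyl]-6-[(tert-butyldimethylsilyl)oxy]-8-hydroxy-3,5,7-trimethylundeca-2,10-dienoate, via boron dienolate 40 (not isolated)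
Conditions: Bu2BOTf, Et3N, CH2Cl2, −78 → 0 °C; then 37, −78 → 0 °C; pH 7 buffer, MeOH, H2O2
Reagents that add atoms: none
Why: Evans aldol of the boron dienolate, which reacts at its α-carbon through a Zimmerman–Traxler chair on the face set by the (R)-benzyl oxazolidinone, fixes C16 (the C17 carbinol is oxidised later) and is matched with the anti-Felkin preference of Z-enolates.

Step 32
Reactants: 41 ethyl (2E,5S,6R,7R,8S,9R)-9-[(R)-4-benzyl-2-oxooxazolidine-3-carbonyl]-6-[(tert-butyldimethylsilyl)oxy]-8-hydroxy-3,5,7-trimethylundeca-2,10-dienoate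
Product: 42 ethyl (2E,5S,6R,7R,8R,9S)-6-[(tert-butyldimethylsilyl)oxy]-8-hydroxy-9-(hydroxymethyl)-3,5,7-trimethylundeca-2,10-dienoate
Conditions: LiBH4, MeOH (1 equiv), THF, 0 °C
Reagents that add atoms: none
Why: Reductive removal of the auxiliary turns the imide carbonyl into the C16 hydroxymethyl group, the conjugated ester again reacting much more slowly.

Step 33
Reactants: 42 ethyl (2E,5S,6R,7R,8R,9S)-6-[(tert-butyldimethylsilyl)oxy]-8-hydroxy-9-(hydroxymethyl)-3,5,7-trimethylundeca-2,10-dienoate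
Product: 44 bis-silyl ether of 42 (primary oxygen as triisopropylsilyl ether; C17 oxygen as triethylsilyl ether; stereocentres as in 42), via mono-TIPS ether 43 (not isolated)
Conditions: TIPSOTf (1.05 equiv), 2,6-lutidine, CH2Cl2, −78 °C; then TESOTf, −78 → 0 °C
Reagents that add atoms: triisopropylsilyl trifluoromethanesulfonate, CC(C)[Si](C(C)C)(C(C)C)OS(=O)(=O)C(F)(F)F; triethylsilyl trifluoromethanesulfonate, CC[Si](CC)(CC)OS(=O)(=O)C(F)(F)F
Why: The bulky triisopropylsilyl triflate silylates only the primary hydroxyl at −78 °C, after which the smaller triethylsilyl triflate caps the hindered C17 hydroxyl in the same flask.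

Step 34
Reactants: 44 bis-silyl ether of 42
Product: 45 C15 aldehyde (the vinyl group of 44 cleaved to a formyl group on C16; other groups and stereocentres as in 44)
Conditions: OsO4 (2 mol%), NaIO4, 2,6-lutidine, dioxane/H2O, rt
Reagents that add atoms: osmium tetroxide, O=[Os](=O)(=O)=O (oxo ligand replenished from NaIO4)
Why: Lemieux–Johnson cleavage: OsO4 dihydroxylates the monosubstituted alkene in preference to the electron-poor trisubstituted enoate and NaIO4 cleaves the diol, with lutidine buffering against epimerisation at C16.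

Step 35
Reactants: 45 C15 aldehyde
Product: 46 (14E)-C13 enal (C16 carries an (E)-2-methyl-3-oxoprop-1-enyl group; other groups as in 44)
Conditions: Ph3P=C(Me)CHO, toluene, 90 °C
Reagents that add atoms: 2-(triphenylphosphoranylidene)propanal, CC(C=O)=P(c1ccccc1)(c1ccccc1)c1ccccc1
Why: Wittig reaction with the stabilised formyl ylide gives the E-trisubstituted enal, and the saturated α-branched aldehyde reacts faster than the enal product.

Step 36
Reactants: 46 (14E)-C13 enal
Product: 47 C12–C24 (12E,14E)-dienyl iodide (ethyl ester; 16-CH2OTIPS; 17-OTES; 19-OTBS)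
Conditions: CrCl2, CHI3, THF/dioxane, 0 °C → rt
Reagents that add atoms: iodoform, IC(I)I
Why: Takai olefination (geminal dichromium species from CHI3 and CrCl2) converts the aldehyde into the E-vinyl iodide with no basic reagent present.

**Part 5. Fragment union and end game**

Step 37
Reactants: 25 (2S,3S,6R)-2-[(1E,3Z,5S)-3-ethyl-6-iodo-5-methylhexa-1,3-dien-1-yl]-6-isopropoxy-3-methyl-3,6-dihydro-2H-pyran; 47 C12–C24 (12E,14E)-dienyl iodide
Product: 49 fully protected C1–C24 ethyl ester (C1 isopropyl acetal; 16-CH2OTIPS; 17-OTES; 19-OTBS), via lithium alkylborate 48 (not isolated)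
Conditions: 25, B-methoxy-9-BBN, t-BuLi, Et2O/THF, −78 °C → rt; then 47, Pd(dppf)Cl2 (10 mol%), AsPh3, K3PO4 (aq), DMF, rt
Reagents that add atoms: none
Why: B-alkyl Suzuki–Miyaura coupling: lithium–iodine exchange in the presence of the borinate traps the alkyllithium as the borate, which transmetalates to the alkenylpalladium formed by oxidative addition of the dienyl iodide to zerovalent palladium, and reductive elimination forms C11–C12 with the E geometry retained.

Step 38
Reactants: 49 fully protected C1–C24 ethyl ester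
Product: 50 C24 carboxylic acid of 49
Conditions: LiOH, THF/MeOH/H2O, rt → 40 °C; then H3PO4 (aq) to pH 5, 0 °C
Reagents that add atoms: lithium hydroxide, [Li+].[OH-]
Why: Saponification is done while C1 is still a base-stable acetal and C17 is still a protected alcohol, so nothing base-labile or epimerisable is present.

Step 39
Reactants: 50 C24 carboxylic acid of 49
Product: 51 C1 lactol C17 alcohol (free acid; 16-CH2OTIPS and 19-OTBS retained; anomer mixture)
Conditions: AcOH/THF/H2O (3:1:1), rt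
Reagents that add atoms: water, O
Why: Aqueous acetic acid hydrolyses the allylic mixed acetal to the lactol and solvolyses the labile triethylsilyl ether, while the tert-butyldimethylsilyl and triisopropylsilyl ethers survive.

Step 40
Reactants: 51 C1 lactol C17 alcohol
Product: 52 bis-silyl kazusamycin A (16-CH2OTIPS; 19-OTBS)
Conditions: Dess–Martin periodinane (3 equiv), NaHCO3, CH2Cl2, 0 °C → rt
Reagents that add atoms: none
Why: Dess–Martin periodinane oxidises both free hydroxyls in one operation, the lactol to the unsaturated lactone and the C17 carbinol to the ketone, under buffered conditions mild enough for the epimerisable C16 centre.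

Step 41
Reactants: 52 bis-silyl kazusamycin A
Product: 53 kazusamycin A
Conditions: HF·pyridine, pyridine, THF, 0 °C → rt
Reagents that add atoms: none
Why: Acidic fluoride removes both remaining silyl ethers without base, avoiding lactone opening, retro-aldol cleavage of the β-hydroxy ketone and epimerisation at C16.

**Compound list**

1 | methyl (R)-3-hydroxy-2-methylpropanoate | COC(=O)[C@H](C)CO | starting material
2 | methyl (R)-3-[(tert-butyldimethylsilyl)oxy]-2-methylpropanoate | COC(=O)[C@H](C)CO[Si](C)(C)C(C)(C)C | intermediate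
3 | (S)-3-[(tert-butyldimethylsilyl)oxy]-2-methylpropan-1-ol | OC[C@H](C)CO[Si](C)(C)C(C)(C)C | intermediate
4 | (R)-3-[(tert-butyldimethylsilyl)oxy]-2-methylpropanal | O=C[C@H](C)CO[Si](C)(C)C(C)(C)C | intermediate
5 | (S)-tert-butyldimethyl[(2-methylbut-3-en-1-yl)oxy]silane | C=C[C@H](C)CO[Si](C)(C)C(C)(C)C | intermediate
6 | (S)-2-methylbut-3-en-1-ol | C=C[C@H](C)CO | intermediate
7 | 2-ethylacrylic acid | C=C(CC)C(=O)O | starting material
8 | (S)-2-methylbut-3-en-1-yl 2-ethylacrylate | C=C[C@H](C)COC(=O)C(=C)CC | intermediate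
9 | (S)-3-ethyl-5-methyl-5,6-dihydro-2H-pyran-2-one | CCC1=C[C@H](C)COC1=O | intermediate
10 | (S,Z)-2-ethyl-5-hydroxy-N-methoxy-N,4-dimethylpent-2-enamide | CC/C(=C/[C@H](C)CO)C(=O)N(C)OC | intermediate
11 | (S,Z)-5-[(tert-butyldimethylsilyl)oxy]-2-ethyl-N-methoxy-N,4-dimethylpent-2-enamide | CC/C(=C/[C@H](C)CO[Si](C)(C)C(C)(C)C)C(=O)N(C)OC | intermediate
12 | (S,Z)-5-[(tert-butyldimethylsilyl)oxy]-2-ethyl-4-methylpent-2-enal | CC/C(=C/[C@H](C)CO[Si](C)(C)C(C)(C)C)C=O | intermediate
13 | (tert-butyldimethylsilyloxy)acetaldehyde | O=CCO[Si](C)(C)C(C)(C)C | starting material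
14 | (2R,3S)-1-[(tert-butyldimethylsilyl)oxy]-3-methylpent-4-en-2-ol | CC(C)(C)[Si](C)(C)OC[C@H](O)[C@@H](C)C=C | intermediate
15 | (2R,3S)-1-[(tert-butyldimethylsilyl)oxy]-3-methylpent-4-en-2-yl acrylate | CC(C)(C)[Si](C)(C)OC[C@H](OC(=O)C=C)[C@@H](C)C=C | intermediate
16 | (5S,6R)-6-{[(tert-butyldimethylsilyl)oxy]methyl}-5-methyl-5,6-dihydro-2H-pyran-2-one | CC(C)(C)[Si](C)(C)OC[C@@H]1OC(=O)C=C[C@@H]1C | intermediate
17 | (5S,6R)-6-{[(tert-butyldimethylsilyl)oxy]methyl}-5-methyl-5,6-dihydro-2H-pyran-2-ol (anomer mixture) | CC(C)(C)[Si](C)(C)OC[C@@H]1OC(O)C=C[C@@H]1C | intermediate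
18 | tert-butyl{[(2R,3S,6R)-6-isopropoxy-3-methyl-3,6-dihydro-2H-pyran-2-yl]methoxy}dimethylsilane | CC(C)(C)[Si](C)(C)OC[C@@H]1O[C@@H](OC(C)C)C=C[C@@H]1C | intermediate
19 | [(2R,3S,6R)-6-isopropoxy-3-methyl-3,6-dihydro-2H-pyran-2-yl]methanol | OC[C@@H]1O[C@@H](OC(C)C)C=C[C@@H]1C | intermediate
20 | (2R,3S,6R)-2-(iodomethyl)-6-isopropoxy-3-methyl-3,6-dihydro-2H-pyran | IC[C@@H]1O[C@@H](OC(C)C)C=C[C@@H]1C | intermediate
21 | tributyl{[(2R,3S,6R)-6-isopropoxy-3-methyl-3,6-dihydro-2H-pyran-2-yl]methyl}phosphonium iodide | CCCC[P+](CCCC)(CCCC)C[C@@H]1O[C@@H](OC(C)C)C=C[C@@H]1C.[I-] | intermediate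
22 | tributyl{[(2R,3S,6R)-6-isopropoxy-3-methyl-3,6-dihydro-2H-pyran-2-yl]methylidene}phosphorane | CCCCP(CCCC)(CCCC)=C[C@@H]1O[C@@H](OC(C)C)C=C[C@@H]1C | intermediate (not isolated)
23 | tert-butyl({(2S,3Z,5E)-4-ethyl-6-[(2S,3S,6R)-6-isopropoxy-3-methyl-3,6-dihydro-2H-pyran-2-yl]-2-methylhexa-3,5-dien-1-yl}oxy)dimethylsilane | CCC(=C/[C@H](C)CO[Si](C)(C)C(C)(C)C)/C=C/[C@@H]1O[C@@H](OC(C)C)C=C[C@@H]1C | intermediate
24 | (2S,3Z,5E)-4-ethyl-6-[(2S,3S,6R)-6-isopropoxy-3-methyl-3,6-dihydro-2H-pyran-2-yl]-2-methylhexa-3,5-dien-1-ol | CCC(=C/[C@H](C)CO)/C=C/[C@@H]1O[C@@H](OC(C)C)C=C[C@@H]1C | intermediate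
25 | (2S,3S,6R)-2-[(1E,3Z,5S)-3-ethyl-6-iodo-5-methylhexa-1,3-dien-1-yl]-6-isopropoxy-3-methyl-3,6-dihydro-2H-pyran | CCC(=C/[C@H](C)CI)/C=C/[C@@H]1O[C@@H](OC(C)C)C=C[C@@H]1C | intermediate
26 | (R)-tert-butyl(3-iodo-2-methylpropoxy)dimethylsilane | IC[C@H](C)CO[Si](C)(C)C(C)(C)C | intermediate
27 | {(2S)-3-[(tert-butyldimethylsilyl)oxy]-2-methylpropyl}lithium | [Li]C[C@H](C)CO[Si](C)(C)C(C)(C)C | intermediate (not isolated)
28 | lithium bis{(2R)-3-[(tert-butyldimethylsilyl)oxy]-2-methylpropyl}cuprate | [Li+].C[C@H](CO[Si](C)(C)C(C)(C)C)C[Cu-]C[C@H](C)CO[Si](C)(C)C(C)(C)C | intermediate (not isolated)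
29 | ethyl (S,E)-6-[(tert-butyldimethylsilyl)oxy]-3,5-dimethylhex-2-enoate | CCOC(=O)/C=C(C)/C[C@H](C)CO[Si](C)(C)C(C)(C)C | intermediate
30 | ethyl (S,E)-6-hydroxy-3,5-dimethylhex-2-enoate | CCOC(=O)/C=C(C)/C[C@H](C)CO | intermediate
31 | ethyl (S,E)-3,5-dimethyl-6-oxohex-2-enoate | CCOC(=O)/C=C(C)/C[C@H](C)C=O | intermediate
32 | (S)-4-benzyl-3-propionyloxazolidin-2-one | CCC(=O)N1[C@@H](Cc2ccccc2)COC1=O | starting material
33 | (Z)-dibutylboron enolate of 32 | C/C=C(\OB(CCCC)CCCC)N1[C@@H](Cc2ccccc2)COC1=O | intermediate (not isolated)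
34 | ethyl (2E,5S,6R,7S)-8-[(S)-4-benzyl-2-oxooxazolidin-3-yl]-6-hydroxy-3,5,7-trimethyl-8-oxooct-2-enoate | CCOC(=O)/C=C(C)/C[C@H](C)[C@@H](O)[C@H](C)C(=O)N1[C@@H](Cc2ccccc2)COC1=O | intermediate
35 | ethyl (2E,5S,6R,7S)-8-[(S)-4-benzyl-2-oxooxazolidin-3-yl]-6-[(tert-butyldimethylsilyl)oxy]-3,5,7-trimethyl-8-oxooct-2-enoate | CCOC(=O)/C=C(C)/C[C@H](C)[C@@H](O[Si](C)(C)C(C)(C)C)[C@H](C)C(=O)N1[C@@H](Cc2ccccc2)COC1=O | intermediate
36 | ethyl (2E,5S,6R,7R)-6-[(tert-butyldimethylsilyl)oxy]-8-hydroxy-3,5,7-trimethyloct-2-enoate | CCOC(=O)/C=C(C)/C[C@H](C)[C@@H](O[Si](C)(C)C(C)(C)C)[C@H](C)CO | intermediate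
37 | ethyl (2E,5S,6R,7S)-6-[(tert-butyldimethylsilyl)oxy]-3,5,7-trimethyl-8-oxooct-2-enoate | CCOC(=O)/C=C(C)/C[C@H](C)[C@@H](O[Si](C)(C)C(C)(C)C)[C@H](C)C=O | intermediate
38 | (R)-4-benzyloxazolidin-2-one | O=C1N[C@H](Cc2ccccc2)CO1 | starting material
39 | (R)-4-benzyl-3-[(E)-but-2-enoyl]oxazolidin-2-one | C/C=C/C(=O)N1[C@H](Cc2ccccc2)COC1=O | intermediate
40 | (Z)-dibutylboron dienolate of 39 | C=C/C=C(\OB(CCCC)CCCC)N1[C@H](Cc2ccccc2)COC1=O | intermediate (not isolated)
41 | ethyl (2E,5S,6R,7R,8S,9R)-9-[(R)-4-benzyl-2-oxooxazolidine-3-carbonyl]-6-[(tert-butyldimethylsilyl)oxy]-8-hydroxy-3,5,7-trimethylundeca-2,10-dienoate | CCOC(=O)/C=C(C)/C[C@H](C)[C@@H](O[Si](C)(C)C(C)(C)C)[C@H](C)[C@H](O)[C@@H](C=C)C(=O)N1[C@H](Cc2ccccc2)COC1=O | intermediate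
42 | ethyl (2E,5S,6R,7R,8R,9S)-6-[(tert-butyldimethylsilyl)oxy]-8-hydroxy-9-(hydroxymethyl)-3,5,7-trimethylundeca-2,10-dienoate | CCOC(=O)/C=C(C)/C[C@H](C)[C@@H](O[Si](C)(C)C(C)(C)C)[C@H](C)[C@H](O)[C@@H](C=C)CO | intermediate
43 | mono-TIPS ether of 42 (primary oxygen silylated, C17 hydroxyl free) | CCOC(=O)/C=C(C)/C[C@H](C)[C@@H](O[Si](C)(C)C(C)(C)C)[C@H](C)[C@H](O)[C@@H](C=C)CO[Si](C(C)C)(C(C)C)C(C)C | intermediate (not isolated)
44 | bis-silyl ether of 42 (16-CH2OTIPS, 17-OTES, 19-OTBS, vinyl on C16) | CCOC(=O)/C=C(C)/C[C@H](C)[C@@H](O[Si](C)(C)C(C)(C)C)[C@H](C)[C@H](O[Si](CC)(CC)CC)[C@@H](C=C)CO[Si](C(C)C)(C(C)C)C(C)C | intermediate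
45 | C15 aldehyde (formyl on C16; silyl groups as in 44) | CCOC(=O)/C=C(C)/C[C@H](C)[C@@H](O[Si](C)(C)C(C)(C)C)[C@H](C)[C@H](O[Si](CC)(CC)CC)[C@@H](C=O)CO[Si](C(C)C)(C(C)C)C(C)C | intermediate
46 | (14E)-C13 enal (silyl groups as in 44) | CCOC(=O)/C=C(C)/C[C@H](C)[C@@H](O[Si](C)(C)C(C)(C)C)[C@H](C)[C@H](O[Si](CC)(CC)CC)[C@@H](/C=C(C)/C=O)CO[Si](C(C)C)(C(C)C)C(C)C | intermediate
47 | C12–C24 (12E,14E)-dienyl iodide (ethyl ester, 16-CH2OTIPS, 17-OTES, 19-OTBS) | CCOC(=O)/C=C(C)/C[C@H](C)[C@@H](O[Si](C)(C)C(C)(C)C)[C@H](C)[C@H](O[Si](CC)(CC)CC)[C@@H](/C=C(C)/C=C/I)CO[Si](C(C)C)(C(C)C)C(C)C | intermediate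
48 | lithium B-alkyl-B-methoxy-9-borabicyclo[3.3.1]nonane borate derived from 25 (boron on C11) | CCC(=C/[C@H](C)C[B-]1(OC)C2CCCC1CCC2)/C=C/[C@@H]1O[C@@H](OC(C)C)C=C[C@@H]1C.[Li+] | intermediate (not isolated)
49 | fully protected C1–C24 ethyl ester (C1 isopropyl acetal, 16-CH2OTIPS, 17-OTES, 19-OTBS) | CCC(=C/[C@H](C)C/C=C/C(C)=C/[C@@H](CO[Si](C(C)C)(C(C)C)C(C)C)[C@@H](O[Si](CC)(CC)CC)[C@@H](C)[C@H](O[Si](C)(C)C(C)(C)C)[C@@H](C)C/C(C)=C/C(=O)OCC)/C=C/[C@@H]1O[C@@H](OC(C)C)C=C[C@@H]1C | intermediate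
50 | C24 carboxylic acid of 49 | CCC(=C/[C@H](C)C/C=C/C(C)=C/[C@@H](CO[Si](C(C)C)(C(C)C)C(C)C)[C@@H](O[Si](CC)(CC)CC)[C@@H](C)[C@H](O[Si](C)(C)C(C)(C)C)[C@@H](C)C/C(C)=C/C(=O)O)/C=C/[C@@H]1O[C@@H](OC(C)C)C=C[C@@H]1C | intermediate
51 | C1 lactol C17 alcohol (free acid, 16-CH2OTIPS, 19-OTBS; anomer mixture) | CCC(=C/[C@H](C)C/C=C/C(C)=C/[C@@H](CO[Si](C(C)C)(C(C)C)C(C)C)[C@@H](O)[C@@H](C)[C@H](O[Si](C)(C)C(C)(C)C)[C@@H](C)C/C(C)=C/C(=O)O)/C=C/[C@@H]1OC(O)C=C[C@@H]1C | intermediate
52 | bis-silyl kazusamycin A (16-CH2OTIPS, 19-OTBS) | CCC(=C/[C@H](C)C/C=C/C(C)=C/[C@@H](CO[Si](C(C)C)(C(C)C)C(C)C)C(=O)[C@@H](C)[C@H](O[Si](C)(C)C(C)(C)C)[C@@H](C)C/C(C)=C/C(=O)O)/C=C/[C@@H]1OC(=O)C=C[C@@H]1C | intermediate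
53 | kazusamycin A | CCC(=C/[C@H](C)C/C=C/C(C)=C/[C@@H](CO)C(=O)[C@@H](C)[C@H](O)[C@@H](C)C/C(C)=C/C(=O)O)/C=C/[C@@H]1OC(=O)C=C[C@@H]1C | target

**Step count and risks**

Total steps: 41. Longest linear sequence: 21 steps (steps 1, 2, 22–29 and 31–41).

The three steps most likely to fail:

1. Step 19 (Wittig union at C6=C7). What may go wrong is erosion of E/Z selectivity at the new double bond, base-induced isomerisation of the Z-enal through its dienolate (which would also scramble C10), or β-elimination of the ring oxygen from the ylide. The fallback sets out from 19 and comes back at 23. Mitsunobu thioetherification of 19 with 1-phenyl-1H-tetrazole-5-thiol (PPh3, DIAD, THF) should give the sulfide 5-({[(2R,3S,6R)-6-isopropoxy-3-methyl-3,6-dihydro-2H-pyran-2-yl]methyl}sulfanyl)-1-phenyl-1H-tetrazole F1. Oxidation with H2O2 and catalytic (NH4)6Mo7O24·4H2O in ethanol should give the sulfone 5-({[(2R,3S,6R)-6-isopropoxy-3-methyl-3,6-dihydro-2H-pyran-2-yl]methyl}sulfonyl)-1-phenyl-1H-tetrazole F2. Julia–Kocienski olefination of F2 (KN(SiMe3)2, DME, −78 °C) with enal 12 should then return to 23, a kinetically E-selective sulfone route replacing the ylide.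

2. Step 37 (B-alkyl Suzuki union at C11–C12). What may go wrong is proton transfer or cyclisation of the transient homoallylic alkyllithium onto the diene before boron capture, and slow transmetalation of the β-branched alkylborate leading to protodeboronation or reduction of the dienyl iodide. The fallback sets out from 25 and comes back at 49. Direct insertion of zinc into 25 (Zn dust activated with Me3SiCl, LiCl, THF, 40 °C) should give, without any alkyllithium, the alkylzinc iodide {(2S,3Z,5E)-4-ethyl-6-[(2S,3S,6R)-6-isopropoxy-3-methyl-3,6-dihydro-2H-pyran-2-yl]-2-methylhexa-3,5-dien-1-yl}zinc iodide F3. Negishi coupling of F3 with 47 (Pd(PPh3)4, THF/N-methylpyrrolidone, rt → 50 °C) should give 49.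

3. Step 39 (one-pot acetal hydrolysis and C17 desilylation). What may go wrong is slow solvolysis of the hindered C17 silyl ether, forcing long exposure of the unsaturated lactol to acid with ring-opening and Z→E isomerisation or dehydration, or partial loss of the other silyl ethers. The fallback sets out from 47 and comes back at 51; it frees the C17 hydroxyl before fragment union. Buffered HF·pyridine (pyridine, THF, 0 °C) on 47 should give the C17 alcohol of the dienyl iodide (17-OH, 19-OTBS, 16-CH2OTIPS) F4. B-alkyl Suzuki coupling of F4 with borate 48 under the conditions of step 37 should give the coupled C17 hydroxy ethyl ester F5. Saponification with LiOH should give the C17 hydroxy acid F6. Brief hydrolysis of the acetal alone with PPTS in acetone/H2O at rt should then give 51.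

**Further compounds**

F1 | step 19 | 5-({[(2R,3S,6R)-6-isopropoxy-3-methyl-3,6-dihydro-2H-pyran-2-yl]methyl}sulfanyl)-1-phenyl-1H-tetrazole | c1ccc(cc1)-n1nnnc1SC[C@@H]1O[C@@H](OC(C)C)C=C[C@@H]1C
F2 | step 19 | 5-({[(2R,3S,6R)-6-isopropoxy-3-methyl-3,6-dihydro-2H-pyran-2-yl]methyl}sulfonyl)-1-phenyl-1H-tetrazole | c1ccc(cc1)-n1nnnc1S(=O)(=O)C[C@@H]1O[C@@H](OC(C)C)C=C[C@@H]1C
F3 | step 37 | {(2S,3Z,5E)-4-ethyl-6-[(2S,3S,6R)-6-isopropoxy-3-methyl-3,6-dihydro-2H-pyran-2-yl]-2-methylhexa-3,5-dien-1-yl}zinc iodide | CCC(=C/[C@H](C)C[Zn]I)/C=C/[C@@H]1O[C@@H](OC(C)C)C=C[C@@H]1C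
F4 | step 39 | C17 alcohol of dienyl iodide 47 (17-OH, 19-OTBS, 16-CH2OTIPS) | CCOC(=O)/C=C(C)/C[C@H](C)[C@@H](O[Si](C)(C)C(C)(C)C)[C@H](C)[C@H](O)[C@@H](/C=C(C)/C=C/I)CO[Si](C(C)C)(C(C)C)C(C)C
F5 | step 39 | coupled C1–C24 ethyl ester with free C17 hydroxyl (C1 isopropyl acetal, 16-CH2OTIPS, 19-OTBS) | CCC(=C/[C@H](C)C/C=C/C(C)=C/[C@@H](CO[Si](C(C)C)(C(C)C)C(C)C)[C@@H](O)[C@@H](C)[C@H](O[Si](C)(C)C(C)(C)C)[C@@H](C)C/C(C)=C/C(=O)OCC)/C=C/[C@@H]1O[C@@H](OC(C)C)C=C[C@@H]1C
F6 | step 39 | C24 carboxylic acid of F5 | CCC(=C/[C@H](C)C/C=C/C(C)=C/[C@@H](CO[Si](C(C)C)(C(C)C)C(C)C)[C@@H](O)[C@@H](C)[C@H](O[Si](C)(C)C(C)(C)C)[C@@H](C)C/C(C)=C/C(=O)O)/C=C/[C@@H]1O[C@@H](OC(C)C)C=C[C@@H]1C
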